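**Retrosynthetic overview**

1. Ring numbering used throughout: C1 (C–CH3), C2 (=CH), C3 (CH–aryl of the chalcone half), C4 (CH–aroyl), C5 (CH–C6H4OH), C6 (CH2). MOMO = methoxymethoxy, prenyl = 3-methylbut-2-enyl.
2. The last events are removal of seven MOM groups and, before that, a two-carbon ring expansion. The cyclohexene C1–C6 grows out of the cyclobutane C1–C4–C5–C6 of a 1-aroyl-2-styrylcyclobutane by breaking C1–C4 and making C3–C4.
3. Enabling feature: C4 carries an aroyl group (enolate acceptor), and the allyl unit C1–C2–C3 ends in the 2,6-dioxygenated arene (cation donor). In the four-membered ring, C1–C4 is therefore a strained push–pull σ-bond, and the neighbouring C5 can steer both new centres.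
4. The cyclobutane is assembled from three pieces: Heck reaction (C3–aryl), Rh-catalysed asymmetric conjugate arylation (C5–aryl, the only catalyst-set stereocentre) and carbonylative Suzuki coupling (C4–aroyl).
5. Ring order: bought cyclopropane → cyclobutanone (3→4, sulfide spiroannulation with methyl vinyl ketone) → cyclobutene → cyclobutane → cyclohexene (4→6). All arenes are bought.

Key step: step 14

The route is written for whichever enantiomer of the diene ligand delivers the aryl group to the face of 15 that gives (R)-C5.

**Route**

Step 1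
Reactants: 1 cyclopropyl phenyl sulfide; 2 methyl vinyl ketone
Product: 4 2-[1-(phenylsulfanyl)cyclopropyl]but-3-en-2-ol (racemic), via 1-lithio-1-(phenylsulfanyl)cyclopropane 3 (not isolated)
Conditions: n-BuLi, THF, 0 °C; 2, −78 °C; H2O
Reagents that add atoms: none
Why: The sulfur-stabilised cyclopropyllithium is a hard nucleophile that should add 1,2 to the enone at low temperature (carbonyl addition, first half of the cyclopropyl sulfide spiroannulation); the new carbinol centre is racemic and is erased in step 2.

Step 2
Reactants: 4 2-[1-(phenylsulfanyl)cyclopropyl]but-3-en-2-ol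
Product: 5 2-ethenyl-2-methylcyclobutan-1-one (racemic)
Conditions: 48% aq HBF4 (cat.), Et2O, 0 °C to rt
Reagents that add atoms: water (O)
Why: Acid ionises the tertiary allylic alcohol, a cyclopropane C–C bond migrates to the cation (cyclopropylcarbinyl-to-cyclobutyl ring expansion of semipinacol type) and the thionium ion is hydrolysed to the ketone; the quaternary centre forms racemic, which is harmless because it becomes sp2 in step 14.

Step 3
Reactants: 5 2-ethenyl-2-methylcyclobutan-1-one
Product: 7 4-ethenyl-4-methylcyclobut-1-en-1-yl trifluoromethanesulfonate (racemic), via lithium enolate 6 (not isolated)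
Conditions: LDA, THF, −78 °C; PhNTf2, −78 to 0 °C
Reagents that add atoms: N-phenylbis(trifluoromethanesulfonimide) (O=S(=O)(N(c1ccccc1)S(=O)(=O)C(F)(F)F)C(F)(F)F)
Why: Only one α-position bears hydrogen, so kinetic deprotonation and O-sulfonylation of the enolate (enol triflate formation) should give a single cyclobutenyl triflate.

Step 4
Reactants: 8 resorcinol
Product: 9 1,3-bis(MOMO)benzene
Conditions: NaH, MOMCl, DMF, 0 °C to rt
Reagents that add atoms: chloromethyl methyl ether (COCCl)
Why: Double O-alkylation of the bis-phenoxide (Williamson-type acetal protection) installs the groups that later direct both lithiations.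

Step 5
Reactants: 9 1,3-bis(MOMO)benzene; 10 prenyl bromide
Product: 12 1,3-bis(MOMO)-2-prenylbenzene, via 2-lithio-1,3-bis(MOMO)benzene 11 (not isolated)
Conditions: n-BuLi, THF, 0 °C; 10, −78 °C to rt
Reagents that add atoms: none
Why: Directed ortho-metalation takes place at the position flanked by both OMOM groups, and the aryllithium is alkylated by the primary allylic bromide in an SN2 reaction.

Step 6
Reactants: 12 1,3-bis(MOMO)-2-prenylbenzene
Product: 14 [2,4-bis(MOMO)-3-prenylphenyl]boronic acid, via 2,4-bis(MOMO)-3-prenylphenyllithium 13 (not isolated)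
Conditions: n-BuLi, TMEDA, THF, −20 to 0 °C; B(OiPr)3, −78 °C; 1 M HCl to pH 6
Reagents that add atoms: triisopropyl borate (CC(C)OB(OC(C)C)OC(C)C); water (O)
Why: A second directed ortho-metalation can only use the position next to one OMOM group, and borylation followed by mild hydrolysis gives the boronic acid.

Step 7
Reactants: 7 4-ethenyl-4-methylcyclobut-1-en-1-yl trifluoromethanesulfonate; 14 [2,4-bis(MOMO)-3-prenylphenyl]boronic acid
Product: 15 [2,4-bis(MOMO)-3-prenylphenyl] 4-ethenyl-4-methylcyclobut-1-enyl ketone (racemic)
Conditions: PdCl2(dppf) (5 mol %), K2CO3, CO (1 atm), THF, 45 °C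
Reagents that add atoms: carbon monoxide ([C-]#[O+])
Why: Carbonylative Suzuki–Miyaura coupling: oxidative addition of the reactive alkenyl triflate, CO insertion and transmetalation should join the aroyl carbon to C4 below the temperature at which the cyclobutene opens.

Step 8
Reactants: 15 [2,4-bis(MOMO)-3-prenylphenyl] 4-ethenyl-4-methylcyclobut-1-enyl ketone; 16 [4-(MOMO)phenyl]boronic acid
Product: 17 [2,4-bis(MOMO)-3-prenylphenyl] (1S,2R)-4-ethenyl-2-[4-(MOMO)phenyl]-4-methylcyclobutyl ketone (aroyl trans to aryl; both epimers at the quaternary carbon C1)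
Conditions: [RhCl(C2H4)2]2 (2.5 mol %), Ph-bod (5.5 mol %, enantiomer chosen for the C5 configuration of 17), KOH (20 mol %), dioxane/H2O 10:1, 30 °C
Reagents that add atoms: none
Why: Rhodium-catalysed asymmetric conjugate arylation (Hayashi–Miyaura reaction), known for cyclobutene-1-carboxylates: the chiral diene ligand selects the face of C5 in both enantiomers of 15 because methyl and vinyl at the remote quaternary carbon differ little in size, and protonation or base equilibration of the enolate places the aroyl group at C4 trans to the new aryl group.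

Step 9
Reactants: 18 2,4-dihydroxyacetophenone
Product: 19 2,4-dihydroxy-3-iodoacetophenone
Conditions: I2, HIO3, EtOH/H2O, rt
Reagents that add atoms: iodine (II); iodic acid (OI(=O)=O)
Why: Electrophilic aromatic iodination with I2/HIO3 should go to the position between the two hydroxyl groups, the most activated site of the hydrogen-bonded resacetophenone.

Step 10
Reactants: 19 2,4-dihydroxy-3-iodoacetophenone
Product: 20 3-iodo-2,4-bis(MOMO)acetophenone
Conditions: NaH, MOMCl, DMF, 0 °C to rt
Reagents that add atoms: chloromethyl methyl ether (COCCl)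
Why: Williamson-type O-alkylation of both phenoxides, with NaH strong enough to break the chelate of the ortho-hydroxy ketone.

Step 11
Reactants: 21 2,4-dihydroxybenzaldehyde
Product: 22 2,4-bis(MOMO)benzaldehyde
Conditions: NaH, MOMCl, DMF, 0 °C to rt
Reagents that add atoms: chloromethyl methyl ether (COCCl)
Why: The same Williamson-type acetal protection makes the aldehyde stable to the basic aldol step.

Step 12
Reactants: 20 3-iodo-2,4-bis(MOMO)acetophenone; 22 2,4-bis(MOMO)benzaldehyde
Product: 23 (E)-1-[3-iodo-2,4-bis(MOMO)phenyl]-3-[2,4-bis(MOMO)phenyl]prop-2-en-1-one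
Conditions: KOH, EtOH/H2O, rt
Reagents that add atoms: none
Why: Claisen–Schmidt condensation: aldol addition of the methyl ketone enolate to the non-enolisable aldehyde and E1cB dehydration give the (E)-enone.

Step 13
Reactants: 17 the vinylcyclobutyl ketone; 23 the iodochalcone
Product: 24 (E)-1-{3-[(E)-2-{(2S,3R)-2-[2,4-bis(MOMO)-3-prenylbenzoyl]-3-[4-(MOMO)phenyl]-1-methylcyclobutyl}ethenyl]-2,4-bis(MOMO)phenyl}-3-[2,4-bis(MOMO)phenyl]prop-2-en-1-one (both epimers at C1)
Conditions: Pd(OAc)2 (10 mol %), n-Bu4NCl, NaHCO3, DMF, 70 °C
Reagents that add atoms: none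
Why: Mizoroki–Heck reaction under ligand-free phase-transfer conditions, as used for vinyl groups on fully substituted carbons (e.g. 2-methylbut-3-en-2-ol) with such 2,6-dioxygenated aryl iodides: insertion puts the aryl group on the terminal carbon, and since the quaternary carbon offers no β-hydrogen, syn elimination can only give the (E)-styrene; the stereocentres are not touched.

Step 14
Reactants: 24 the styrylcyclobutane (both C1 epimers)
Product: 26 (E)-1-{3-[(1R,5R,6S)-6-[2,4-bis(MOMO)-3-prenylbenzoyl]-5-[4-(MOMO)phenyl]-3-methylcyclohex-2-en-1-yl]-2,4-bis(MOMO)phenyl}-3-[2,4-bis(MOMO)phenyl]prop-2-en-1-one, via ring-opened zwitterion 25 (not isolated)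
Conditions: Sc(OTf)3 (10 mol %), 2,6-di-tert-butyl-4-methylpyridine (20 mol %), 4 Å MS, CH2Cl2, −40 to 0 °C; chromatography
Reagents that add atoms: none
Why: Proposed new method: Sc(III), chelated by the ketone and the ortho-OMOM oxygen, polarises the only push–pull σ-bond of 24, C1–C4 (tertiary, allylic and vinylogously benzylic to the 2,6-dialkoxyaryl donor on one side, α to the aroyl acceptor on the other), which heterolyses with release of ring strain to the 1,4-zwitterion 25, and the enolate carbon C4 recombines with the far allyl terminus C3, so that the four-membered ring C1–C4–C5–C6 grows by C2 and C3 into the cyclohexene. The closest known reaction types are the Lewis-acid opening of donor–acceptor cyclobutanes to 1,4-zwitterions and the zwitterionic or thermal vinylcyclobutane-to-cyclohexene 1,3-shift of polar [2+2] adducts; what is new is their use on a monoketone-activated styrylcyclobutane. The single ring closure is a 6-(enolexo)-endo-trig attack of the ketone enolate on the allyl cation, possible only from the rotamer of 24 in which C6 and C3 are cis about C1–C2, while closure at C1 or at oxygen only regenerates 24 or gives a 2-styryldihydropyran that re-ionises (or undergoes a Claisen shift) to the same product. C1 and C4 are planar in 25, so both C1 epimers converge and C5 is the only stereochemical input: C4 is set trans to the C5 aryl group because the enolate reacts in the conformer with C5–H in the enolate plane (A1,3 strain) and bonds on the face that carries the C6 tether, and C3 is set cis to the aroyl group by the compact, Coulomb-stabilised endo-type boat in which the metal enolate lies under the cation, the (E)-aryl group points outwards and the C5 aryl group is exo, away from the C1 methyl group. The step needs bond selectivity (C1–C4 over C4–C5 and C1–C6), which is secured by the far better cation at C1/C3 than at the secondary 4-alkoxybenzyl C5 and by the absence of an acceptor at C6, and it needs collapse to outrun Grob-type cycloreversion, which low temperature and a weakly polar solvent should favour.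

Step 15
Reactants: 26 the hepta-MOM ether
Product: 27 (E)-1-{3-[(1R,5R,6S)-6-[2,4-dihydroxy-3-prenylbenzoyl]-5-(4-hydroxyphenyl)-3-methylcyclohex-2-en-1-yl]-2,4-dihydroxyphenyl}-3-(2,4-dihydroxyphenyl)prop-2-en-1-one (target CNP0218862.1)
Conditions: HCl (1.25 M in MeOH), THF, 40 °C
Reagents that add atoms: none
Why: Acid-catalysed transacetalisation to methanol should cleave all seven aryl MOM ethers under conditions commonly tolerated by prenylated 2'-hydroxychalcones, and no stereocentre is touched.

**Compound list**

1 | cyclopropyl phenyl sulfide | C1CC1Sc1ccccc1 | starting material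
2 | methyl vinyl ketone | CC(=O)C=C | starting material
3 | 1-lithio-1-(phenylsulfanyl)cyclopropane | [Li]C1(CC1)Sc1ccccc1 | intermediate
4 | 2-[1-(phenylsulfanyl)cyclopropyl]but-3-en-2-ol (racemic) | CC(O)(C=C)C1(CC1)Sc1ccccc1 | intermediate
5 | 2-ethenyl-2-methylcyclobutan-1-one (racemic) | CC1(C=C)CCC1=O | intermediate
6 | lithium enolate of 5 | [Li]OC1=CCC1(C)C=C | intermediate
7 | 4-ethenyl-4-methylcyclobut-1-en-1-yl triflate (racemic) | CC1(C=C)CC=C1OS(=O)(=O)C(F)(F)F | intermediate
8 | resorcinol | Oc1cccc(O)c1 | starting material
9 | 1,3-bis(MOMO)benzene | COCOc1cccc(OCOC)c1 | intermediate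
10 | prenyl bromide | CC(C)=CCBr | starting material
11 | 2-lithio-1,3-bis(MOMO)benzene | [Li]c1c(OCOC)cccc1OCOC | intermediate
12 | 1,3-bis(MOMO)-2-prenylbenzene | COCOc1cccc(OCOC)c1CC=C(C)C | intermediate
13 | 2,4-bis(MOMO)-3-prenylphenyllithium | [Li]c1ccc(OCOC)c(CC=C(C)C)c1OCOC | intermediate
14 | [2,4-bis(MOMO)-3-prenylphenyl]boronic acid | OB(O)c1ccc(OCOC)c(CC=C(C)C)c1OCOC | intermediate
15 | aryl 4-ethenyl-4-methylcyclobut-1-enyl ketone (racemic) | C=CC1(C)CC=C1C(=O)c1ccc(OCOC)c(CC=C(C)C)c1OCOC | intermediate
16 | [4-(MOMO)phenyl]boronic acid | OB(O)c1ccc(OCOC)cc1 | starting material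
17 | aryl (1S,2R)-4-ethenyl-2-[4-(MOMO)phenyl]-4-methylcyclobutyl ketone, both epimers at the quaternary carbon | C=CC1(C)C[C@@H](c2ccc(OCOC)cc2)[C@@H]1C(=O)c1ccc(OCOC)c(CC=C(C)C)c1OCOC | intermediate
18 | 2,4-dihydroxyacetophenone | CC(=O)c1ccc(O)cc1O | starting material
19 | 2,4-dihydroxy-3-iodoacetophenone | CC(=O)c1ccc(O)c(I)c1O | intermediate
20 | 3-iodo-2,4-bis(MOMO)acetophenone | CC(=O)c1ccc(OCOC)c(I)c1OCOC | intermediate
21 | 2,4-dihydroxybenzaldehyde | O=Cc1ccc(O)cc1O | starting material
22 | 2,4-bis(MOMO)benzaldehyde | O=Cc1ccc(OCOC)cc1OCOC | intermediate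
23 | (E)-iodochalcone, tetra-MOM | COCOc1ccc(C(=O)/C=C/c2ccc(OCOC)cc2OCOC)c(OCOC)c1I | intermediate
24 | (E)-styrylcyclobutane, hepta-MOM, (C4 S, C5 R), both C1 epimers | COCOc1ccc(C(=O)/C=C/c2ccc(OCOC)cc2OCOC)c(OCOC)c1/C=C/C1(C)C[C@@H](c2ccc(OCOC)cc2)[C@@H]1C(=O)c1ccc(OCOC)c(CC=C(C)C)c1OCOC | intermediate
25 | ring-opened 1,4-zwitterion (drawn without Sc; Z-enolate, cisoid allyl cation) | CC(C)=CCc1c(OCOC)ccc(/C([O-])=C/[C@@H](C/C(C)=C\[CH+]c2c(OCOC)ccc(C(=O)/C=C/c3ccc(OCOC)cc3OCOC)c2OCOC)c2ccc(OCOC)cc2)c1OCOC | intermediate
26 | hepta-MOM ether of the target, (C3 R, C4 S, C5 R) | CC(C)=CCc1c(OCOC)ccc(C(=O)[C@@H]2[C@H](c3c(OCOC)ccc(C(=O)/C=C/c4ccc(OCOC)cc4OCOC)c3OCOC)C=C(C)C[C@H]2c2ccc(OCOC)cc2)c1OCOC | intermediate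
27 | target CNP0218862.1 | CC(C)=CCc1c(O)ccc(C(=O)[C@@H]2[C@H](c3c(O)ccc(C(=O)/C=C/c4ccc(O)cc4O)c3O)C=C(C)C[C@H]2c2ccc(O)cc2)c1O | target

**Step count**

Total step count: 15.
Longest linear sequence: 8 steps (1, 2, 3, 7, 8, 13, 14, 15, or equally 4, 5, 6, 7, 8, 13, 14, 15).

**Steps most likely to fail**

1. Step 14 (Proposed new method).
   - What may go wrong: the zwitterion may close with poor facial selectivity at C3 (endo- versus exo-type boat). It may fragment in a Grob-type cycloreversion to enone and diene. MOM groups may be lost at the Lewis acid.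
   - Fallback (known chemistry, sets out from 24 and comes back at 26): the approach changes from a stereoconvergent ionic collapse to a stereospecific thermal 1,3-shift on one epimer. The C1 epimers of 24 are separated by chromatography. The cis-styryl epimer of 24 F1 (styryl cis to the C5 aryl group) is heated without additive (toluene, 120 °C, sealed tube, BHT). This classical thermal vinylcyclobutane-to-cyclohexene rearrangement runs through a short-lived diradical. In it, C4 should slide over the allyl face that it already occupies. This least-motion path turns the C5 aryl group exo and should lead to the 3,4-cis-4,5-trans array of 26, so C1 rather than a conformational preference dictates C3.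

2. Step 8.
   - What may go wrong: the strained enone 15 may undergo electrocyclic opening. The substrate bias from C1 may override catalyst control, so that the enantiopurity at C5 falls.
   - Fallback (sets out from 7 and comes back at 17): the stereocentre is set on the ester, the substrate class for which this arylation is established, and the aroyl group is brought in afterwards. Pd-catalysed methoxycarbonylation of 7 (Pd(OAc)2, PPh3, Et3N, CO, MeOH, rt) gives methyl 4-ethenyl-4-methylcyclobut-1-ene-1-carboxylate F2. Rh/chiral-diene arylation with 16 gives methyl (1S,2R)-4-ethenyl-2-[4-(MOMO)phenyl]-4-methylcyclobutane-1-carboxylate F3. Treatment with i-PrMgCl and MeNHOMe·HCl converts it into the N-methoxy-N-methylamide F4. Addition of the aryllithium 13 (made from 12 as in step 6) gives 17.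

3. Step 13.
   - What may go wrong: the hindered arylpalladium species may insert slowly into the neopentyl-type vinyl group. Arylation or reduction at the chalcone C=C, or thermal opening of the product, could then take over.
   - Fallback (sets out from 17 and 20 and comes back at 26): the enone is kept out of the coupling and out of the ring expansion, and is built last. Heck reaction of 17 with the simpler iodide 20 gives the acetyl-substituted styrylcyclobutane F5. The conditions of step 14 turn it into the acetyl-substituted cyclohexene F6. Claisen–Schmidt condensation of F6 with 22 (KOH, EtOH, rt, short contact to spare C4) gives 26.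

**Further compounds**

F1 | step 14 | cis-styryl epimer of 24 (styryl cis to the C5 aryl group) | COCOc1ccc(C(=O)/C=C/c2ccc(OCOC)cc2OCOC)c(OCOC)c1/C=C/[C@@]1(C)C[C@@H](c2ccc(OCOC)cc2)[C@@H]1C(=O)c1ccc(OCOC)c(CC=C(C)C)c1OCOC
F2 | step 8 | methyl 4-ethenyl-4-methylcyclobut-1-ene-1-carboxylate (racemic) | C=CC1(C)CC=C1C(=O)OC
F3 | step 8 | methyl (1S,2R)-4-ethenyl-2-[4-(MOMO)phenyl]-4-methylcyclobutane-1-carboxylate, both epimers at the quaternary carbon | C=CC1(C)C[C@@H](c2ccc(OCOC)cc2)[C@@H]1C(=O)OC
F4 | step 8 | (1S,2R)-4-ethenyl-N-methoxy-2-[4-(MOMO)phenyl]-N,4-dimethylcyclobutane-1-carboxamide | C=CC1(C)C[C@@H](c2ccc(OCOC)cc2)[C@@H]1C(=O)N(C)OC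
F5 | step 13 | acetyl-substituted (E)-styrylcyclobutane, both C1 epimers | COCOc1ccc(C(C)=O)c(OCOC)c1/C=C/C1(C)C[C@@H](c2ccc(OCOC)cc2)[C@@H]1C(=O)c1ccc(OCOC)c(CC=C(C)C)c1OCOC
F6 | step 13 | acetyl-substituted cyclohexene (C3 R, C4 S, C5 R) | CC(C)=CCc1c(OCOC)ccc(C(=O)[C@@H]2[C@H](c3c(OCOC)ccc(C(C)=O)c3OCOC)C=C(C)C[C@H]2c2ccc(OCOC)cc2)c1OCOC
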